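The numbers in the tables stem from a simulated flask on assumed constants.

Look at the plateau.

all flasks: initiator 2.5 mol%
- oak: starting material 5 mM; partner 0.70 equiv; scavenger 1.2 equiv; run made earlier
- ash: starting material 5 mM; partner 0.70 equiv; scavenger 2.2 equiv; run made earlier
- north: starting material 5.0 mM; partner 0.700 equiv; scavenger 1.00 equiv; time 6.0 min
- south-west: starting material 5.0 mM; partner 0.700 equiv; scavenger 1.50 equiv; time 6.0 min

| run | time / min | starting material / % | product / % |
|---|---|---|---|
| oak | 0.250 | 58.2 | 36.2 |
| oak | 0.333 | 49.5 | 47.8 |
| oak | 0.500 | 36.6 | 60.5 |
| oak | 0.833 | 30.3 | 69.0 |
| oak | 1.33 | 30.9 | 70.0 |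
| oak | 2.00 | 30.0 | 70.1 |
| oak | 3.00 | 29.6 | 69.5 |
| ash | 0.250 | 59.8 | 37.0 |
| ash | 0.333 | 50.7 | 47.7 |
| ash | 0.500 | 37.5 | 60.4 |
| ash | 0.833 | 30.7 | 70.0 |
| ash | 1.33 | 28.9 | 70.0 |
| ash | 2.00 | 30.6 | 70.8 |
| ash | 3.00 | 29.8 | 70.4 |

(standard deviation of a reading: 0.5 percentage points)

- a species is counted by the starting material in it: one ended chains A counts as two
- amounts and yields of released group count idle adduct too
- steps that have been proposed: scavenger + released group -> scavenged by-product; 2 second chain carrier -> ended chains B; initiator -> 2 initiating radical; 2 first chain carrier -> ended chains A; partner + first chain carrier -> product + second chain carrier; starting material + second chain carrier -> released group + first chain carrier; starting material + initiating radical -> capped initiator + first chain carrier; starting material + released group <-> idle adduct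

1. part of the starting material that has reacted at the end, north
2. part of the starting material that has reacted at the end, south-west
3. what raising the equivalents of scavenger from its lowest to its highest value here does to the part of the starting material that has reacted (changes below 5 percentage points count as none) (it rises / no change / it falls)

Two colleagues argue at the board, and I call them Clock and Stock. Clock reads the oak run as a step response: starting material falls from 58.2% at 0.250 min to 36.6% at 0.500 min, a time constant of 0.539 min as read. Since 6.0 min is 11.1 such constants, Clock calls the flat stretch a stall and expects >99.9% reacted in north and in south-west.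

Stock freezes the two chain carriers, which go round unchanged, and counts. Each turn spends one partner and one starting material and gives one product and one released group. So the part reacted by chain turns has a ceiling, the smaller of the charges of partner and starting material as a fraction of the starting material: 0.700 here, with partner as the limiting reagent. The oak run stands at 69.5% product at 3.00 min, and the ash run at 70.4%.

Scavenger has to take up one released group per turn. North's 1.00 equiv exceeds the ceiling by 0.300, so I side with Stock: both flasks stop near the ceiling, with no trend.

The forecast gives 70% for north, 70% for south-west and no change: “Six minutes is ample”.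

The flask gives 70.1% in north and 70.1% in south-west, against the ceiling of 0.700; for the trend the answer is no change, a change of 0 percentage points. In north, partner stands at 0% of its charge while 30% of the starting material remains.

    scavenger + released group → scavenged by-product (k = 39.0 L mol⁻¹ s⁻¹)
    2 second chain carrier → ended chains B (k = 1.00 × 10⁷ L mol⁻¹ s⁻¹)
    initiator → 2 initiating radical (k = 3.70 × 10⁻⁵ s⁻¹)
    2 first chain carrier → ended chains A (k = 1.00 × 10⁶ L mol⁻¹ s⁻¹)
    partner + first chain carrier → product + second chain carrier (k = 1.80 × 10⁶ L mol⁻¹ s⁻¹)
    starting material + second chain carrier → released group + first chain carrier (k = 2.50 × 10⁶ L mol⁻¹ s⁻¹)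
    starting material + initiating radical → capped initiator + first chain carrier (k = 5.50 × 10⁷ L mol⁻¹ s⁻¹)
    starting material + released group ⇌ idle adduct, settled at all times (K = 130 L mol⁻¹)

Clock's region is a flask where partner outlasts the starting material. The neighbour flask is south-west with 1.20 equiv of partner. Its ceiling is 1.00, now the starting material's own charge, and that leaves 16.7% of the partner unspent. The neighbour flask reaches 100% reacted, Clock's figure, with 17% of its partner still there.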